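## The problem

Target 16 is a flavanone. Ring A, a phloroglucinol, is fused through C4a–C8a to the dihydropyranone ring C, which carries the 2,4,6-trihydroxyphenyl ring B at C2; a lavandulyl chain sits on C6 between the hydroxyls on C5 and C7, and C8 is unsubstituted. The first difficulty is regiochemical: the three oxygens of ring A are nearly equivalent, so a route that closes ring C onto a preformed 2-alkylphloroglucinol, or alkylates a preformed 5,7-dihydroxychromanone, must tell C6 from C8 and the C5 oxygen from O1. There are two stereocentres, C2 (S) and the side-chain carbon C2″ (S by the sequence rule, with the spatial arrangement of (R)-lavandulol). They lie seven bonds apart across a planar ring, so neither can control the other and each must be set on its own. C2 is the fragile one: it is a benzylic ether carbon β to the C4 ketone, so base opens ring C through the C3 enolate, and free ring-B hydroxyls add a quinone-methide-type opening; both erase the configuration. The side chain holds a 1,1-disubstituted and a trisubstituted alkene next to ortho phenols, which rules out strong protic or Lewis acids (chroman formation), hydrogenation and electrophilic oxidants. The feature that opens the way is the alternation around ring A: oxygen on C5, C7 and C8a, carbon (acyl, alkyl, hydrogen) on C4a, C6 and C8. C5–C6–C7–C8 is therefore a 2-alkylacetoacetate in disguise, and C4a=C8a, with O1 already on C8a and the ketone on C4a, is the enol-ether double bond of a 2-aryl-2,3-dihydropyran-4-one.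

## Retrosynthesis

**16 ⇐ 15.** Only the three aryl ester C–O bonds of ring B are cut. Acetates are chosen over ethers because they make ring B electron-poor through the whole route: the C2–O1 bond cannot ionise, ring B does not compete in the bromination, and no quinone methide can form before the last step. The forward reaction must unveil five phenols at near-neutral pH without acid (side-chain alkenes) or real base (C2).

**15 ⇐ 6 + 12.** The C8–C8a and C4a–C5 bonds are cut, which removes ring A.
- Against its neighbours: cutting ring C (O1–C2 or C3–C4) hands the 6-versus-8 question to a ring closure that can use either ortho oxygen. Cutting the C6–CH2 bond asks for C-alkylation of a phloroglucinol with a β-branched, non-allylic electrophile.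
- Here the regiochemistry is written into the two partners. Pyranone 6 already has O1 on C8a and the ketone on C4a. Diene 12 carries its alkyl group on the carbon flanked by both oxygens.
- The bromine on C4a supplies the oxidation level of the arene. Because it replaces the acidic C4a–H, it also blocks β-elimination of O1 from C8a, which would aromatise ring A without the ring oxygen.
- The cut is convergent: each half holds one stereocentre and is three to four steps from commercial material.
- The forward step must pair the diene CH2 terminus with C8a, shed the bromine as bromide and the methoxy group, and do so without base strong enough to open ring C.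

**6 ⇐ 5.** The C–Br bond is cut. The enol-ether carbon C5 of the pyranone (C4a of the target) is its only nucleophilic position, so electrophilic bromination needs no directing help; the alternative of carrying bromine through the ring-forming step would complicate the asymmetric catalysis.

**5 ⇐ 2 + 3; 2 ⇐ 1.** The C2–C3 and O1–C6 bonds of the pyranone are cut (O1–C8a in target numbering), a formal hetero-Diels–Alder disconnection to aldehyde 2 and silyloxydiene 3. This is the only step that creates C2, and it does so at an aldehyde carbon under catalyst control, which is far better precedented than setting C2 on a finished chromanone. Aldehyde 2 is the triacetate of commercial 1. The forward reaction must cope with a di-ortho-substituted aldehyde.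

**12 ⇐ 11 ⇐ 10.** Two O–Si bonds are cut in turn. The stepwise sequence (enol ether first, then γ-deprotonation and silylation of the ester dienolate) is the standard way to 2-alkyl-1-methoxy-1,3-bis(silyloxy)dienes and fixes which carbon becomes the nucleophilic terminus.

**10 ⇐ 8 + 9; 8 ⇐ 7.** The bond between the acetoacetate α-carbon and the lavandulyl CH2 is cut. The side-chain stereocentre comes unchanged from (R)-lavandulol 7 through iodide 8; it is β to the reacting carbon and never acidic. The alternative of making the side-chain stereocentre by asymmetric synthesis would cost several steps for a unit that can be bought. The forward alkylation must put a soft enolate onto a β-branched primary iodide without elimination.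

## Roads not taken

**Alternative 1:** Ring C is cut at C4a–C4, C4–C3 and O1–C2. Iodophenol A1 (ring A complete, with the side chain and two methoxymethyl ethers), arylacetylene A2 and a one-carbon carbonyl unit would be joined by carbonylative Sonogashira coupling and 6-endo closure to flavone A3. A3 then needs enantioselective conjugate reduction of C2=C3 and acidic removal of five methoxymethyl groups.
- Merits: the three-component annulation is a proven reaction, which the chosen key step is not, and ring-A regiochemistry is locked once A1 is in hand.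
- Weak points: A1 is a hexasubstituted benzene whose own synthesis contains the whole regiochemical problem. C2 would be created by reducing a β,β-disubstituted enone bearing a di-ortho-substituted aryl group while two isolated alkenes must survive. The acidic endgame invites chroman formation.
- Comparison: against the better precedent of this ring closure, the chosen plan sets C2 at an aldehyde, needs no arene with six different substituents and ends at neutral pH.

**Alternative 2:** Ring C is cut at C3–C4 and O1–C2. Salicylaldehyde A4 would be turned into an alkoxy ortho-quinone methide and trapped by styrene A5 in an inverse-demand hetero-Diels–Alder reaction, giving 4-methoxyflavan A6.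
- Merits: it is convergent, builds ring C and joins ring B in one step, and carries no enolisable ketone until late.
- Weak points: nothing controls the absolute configuration at C2, since the remote side-chain centre cannot and no catalyst is known for this cation. A5 is an electron-poor, di-ortho-substituted styrene where the heterodiene wants an electron-rich one. The cation is generated with acid beside the side-chain alkenes. C4 must later be oxidised to the ketone in a molecule full of electron-rich rings. A4 again presupposes a regiodefined pentasubstituted ring A.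
- Comparison: it is no shorter, and the chosen plan has C4 at the ketone level from the start and sets C2 by catalysis.

**Alternative 3:** Only C4–C4a is cut. Acid A7, activated as a mixed triflic anhydride, would acylate the ring-A carbon ortho to the ether oxygen to give flavanone A8.
- Merits: regiochemistry is solved by the mirror symmetry of ring A, which is as good as the polarity control of the chosen plan. The ring-closing event, an intramolecular Friedel–Crafts acylation to a chromanone, is closer to known chemistry than the chosen key step.
- Weak points: the symmetric phenol behind A7 still needs C-lavandulylation between two oxygens. The aryl ether must be made stereospecifically at a doubly ortho-substituted benzylic carbon. Under acylating conditions the β-aryloxy acid can eliminate the phenol, and a strongly electrophilic acylating species would sit next to two nucleophilic alkenes.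
- Comparison: the chosen plan sets against its better precedent a lavandulyl group introduced by enolate alkylation, a C2 centre made at an aldehyde, and a key step run without acid.

Key step: step 8

Remarks on the chemistry:
- "Lavandulyl" stands for 5-methyl-2-(prop-1-en-2-yl)hex-4-en-1-yl. The side-chain centre is never touched; its descriptor is R in 7 and 8 and S from 10 onward only because the CH2 substituent drops below isopropenyl in priority.
- (R)-Lavandulol is taken as purchasable in enantiopure form; if only the racemate is at hand, lipase-mediated acylation resolves it.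
- The sense of induction in step 2 is assumed to be that of simple aromatic aldehydes with this catalyst ((S)-BINOL, Si-face addition, 2S); if the di-ortho-substituted aldehyde responds the other way, (R)-BINOL is used.

## Route

**Step 1**
Reactants: 1 2,4,6-trihydroxybenzaldehyde
Product: 2 2,4,6-triacetoxybenzaldehyde
Conditions: Ac2O, pyridine, DMAP (cat.), CH2Cl2, 0 °C → rt
Reagents that add atoms: acetic anhydride, CC(=O)OC(C)=O
Why: Exhaustive O-acetylation of the phenols (DMAP-catalysed acyl transfer); the acetates keep ring B electron-poor for every later step.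

**Step 2**
Reactants: 2 2,4,6-triacetoxybenzaldehyde; 3 (E)-1-methoxy-3-(trimethylsilyloxy)buta-1,3-diene
Product: 5 (2S)-2-(2,4,6-triacetoxyphenyl)-2,3-dihydro-4H-pyran-4-one, via silyl aldol adduct 4 (not isolated)
Conditions: Ti(OiPr)4 (10 mol %), (S)-BINOL (20 mol %), 4 Å MS, Et2O, −20 °C; then CF3CO2H, CH2Cl2, 0 °C
Reagents that add atoms: none
Why: Catalytic asymmetric Mukaiyama aldol addition of the silyloxydiene to the aldehyde, then acid-induced cyclisation with loss of the methoxy group (formal hetero-Diels–Alder reaction), a sequence well established for aromatic aldehydes. The chiral titanium–BINOL complex differentiates the aldehyde faces, and Si-face attack gives the 2S centre.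

**Step 3**
Reactants: 5 (2S)-2-(2,4,6-triacetoxyphenyl)-2,3-dihydro-4H-pyran-4-one
Product: 6 (2S)-5-bromo-2-(2,4,6-triacetoxyphenyl)-2,3-dihydro-4H-pyran-4-one
Conditions: NBS, CH2Cl2, 0 °C → rt, dark
Reagents that add atoms: N-bromosuccinimide, O=C1CCC(=O)N1Br
Why: Electrophilic α-bromination of the vinylogous ester (attack of Br+ at the enol-ether carbon C5, then loss of the C5 proton from the oxocarbenium ion), a standard halogenation of 2,3-dihydropyran-4-ones. The acetylated arene is too deactivated to compete, and C2 is not involved.

**Step 4**
Reactants: 7 (R)-lavandulol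
Product: 8 (R)-lavandulyl iodide
Conditions: I2, PPh3, imidazole, CH2Cl2, 0 °C → rt
Reagents that add atoms: iodine, II
Why: Appel-type iodination, SN2 displacement of the alkoxyphosphonium ion by iodide at the primary carbon; the stereocentre is one carbon away and untouched.

**Step 5**
Reactants: 8 (R)-lavandulyl iodide; 9 methyl acetoacetate
Product: 10 methyl (4S)-2-acetyl-7-methyl-4-(prop-1-en-2-yl)oct-6-enoate (both C2 epimers)
Conditions: NaH, THF–DMF, 0 °C (9 in excess); then 8, 60 °C
Reagents that add atoms: none
Why: Acetoacetic ester alkylation (SN2) by the soft, weakly basic sodium enolate, which limits E2 at the β-branched iodide; excess 9 suppresses dialkylation. The new α-centre forms as a mixture, which does not matter because it becomes sp2 in steps 6 and 7.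

**Step 6**
Reactants: 10 methyl (4S)-2-acetyl-7-methyl-4-(prop-1-en-2-yl)oct-6-enoate
Product: 11 methyl 2-[(2S)-lavandulyl]-3-(trimethylsilyloxy)but-2-enoate (E/Z mixture)
Conditions: Me3SiCl, Et3N, PhMe, rt, 48–72 h
Reagents that add atoms: chlorotrimethylsilane, C[Si](C)(C)Cl
Why: O-silylation of the enolised β-keto ester, the standard first stage in making 1,3-bis(silyloxy)dienes from 2-alkylacetoacetates.

**Step 7**
Reactants: 11 methyl 2-[(2S)-lavandulyl]-3-(trimethylsilyloxy)but-2-enoate
Product: 12 1-methoxy-2-[(2S)-lavandulyl]-1,3-bis(trimethylsilyloxy)buta-1,3-diene (either ketene-acetal geometry)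
Conditions: LiN(iPr)2, THF, −78 °C; then Me3SiCl, −78 °C → rt; used crude
Reagents that add atoms: chlorotrimethylsilane, C[Si](C)(C)Cl
Why: Kinetic γ-deprotonation of the vinylogous ester at its methyl group and O-silylation of the ester dienolate give the bis(silyloxy)diene. The ketene-acetal geometry is immaterial, and the allylic side-chain C–H is far less acidic than the γ-methyl.

**Step 8**
Reactants: 6 (2S)-5-bromo-2-(2,4,6-triacetoxyphenyl)-2,3-dihydro-4H-pyran-4-one; 12 1-methoxy-2-[(2S)-lavandulyl]-1,3-bis(trimethylsilyloxy)buta-1,3-diene
Product: 15 (2S)-5,7-dihydroxy-6-[(2S)-lavandulyl]-2-(2,4,6-triacetoxyphenyl)chroman-4-one, via cis-fused bromo cycloadduct 13 (not isolated), via 7-O-trimethylsilyl flavanone 14 (not isolated)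
Conditions: 12 (2.5 equiv), 2,4,6-collidine (3 equiv), PhMe, 90 °C, sealed tube; then aq. citric acid, THF, 0 °C → rt
Reagents that add atoms: none
Why: Proposed new method: the nucleophilic CH2 terminus (C4′) of diene 12 bonds to C8a, the β-carbon of the α-bromo vinylogous ester 6, and the ketene-acetal carbon (C1′) bonds to the bromine-bearing C4a, either in one asynchronous [4+2] event or by Mukaiyama–Michael addition followed by 6-(enolexo)-exo-trig closure of the α-bromo enolate onto the ester-level carbon; both give cis-fused adduct 13 and close ring A across C4a–C8a. The closest known reaction type is the regiospecific Diels–Alder–aromatisation of 1-methoxy-1,3-bis(silyloxy)dienes and related vinylketene acetals with halogenated quinones and α-halo enones; a β-alkoxy-α-bromo enone has not been used in this way. In 13 the mixed methyl silyl ketal at C5 collapses to the C5 carbonyl with loss of MeOSiMe3, γ-enolisation through C8 places two double bonds in ring A, and loss of bromide from the now doubly allylic C4a together with the C8a proton is an aromatisation for which the weak base collidine should suffice (giving 14); mild acid then frees the C7 hydroxyl. No stereocentre is formed: C2 and the side-chain centre arrive with 6 and 12, and neither collidine at 90 °C nor citric acid is basic enough to open ring C through the C3 enolate or acidic enough to cyclise the alkenes onto the new phenols. The one selectivity required is regiochemical and is set by polarity: the most nucleophilic diene carbon pairs with the only electrophilic carbon of the enone, which puts the lavandulyl group on C6 between the two new hydroxyls and leaves C8 unsubstituted. The bromine supplies the oxidation level of the arene and, by replacing the acidic C4a–H, shuts off E1cB expulsion of O1 from C8a; the alkyl group on C2′ likewise shuts off the [3+3] salicylate mode, which would need C2′ to become quaternary.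

**Step 9**
Reactants: 15 (2S)-5,7-dihydroxy-6-[(2S)-lavandulyl]-2-(2,4,6-triacetoxyphenyl)chroman-4-one
Product: 16 (2S)-5,7-dihydroxy-6-[(2S)-lavandulyl]-2-(2,4,6-trihydroxyphenyl)chroman-4-one
Conditions: NH4OAc, MeOH–H2O (4:1), rt
Reagents that add atoms: none
Why: Ammonium acetate in aqueous methanol cleaves aryl acetates chemoselectively at near-neutral pH (mild solvolysis). This avoids the base that would open ring C and erode C2, and the acid that would close chroman rings onto the side-chain alkenes.

## Compound list

1 | 2,4,6-trihydroxybenzaldehyde | O=Cc1c(O)cc(O)cc1O | starting material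
2 | 2,4,6-triacetoxybenzaldehyde (2-formylbenzene-1,3,5-triyl triacetate) | O=Cc1c(OC(C)=O)cc(OC(C)=O)cc1OC(C)=O | intermediate
3 | (E)-1-methoxy-3-(trimethylsilyloxy)buta-1,3-diene | CO/C=C/C(=C)O[Si](C)(C)C | starting material
4 | (1E,5S)-1-methoxy-5-(2,4,6-triacetoxyphenyl)-5-(trimethylsilyloxy)pent-1-en-3-one | CO/C=C/C(=O)C[C@@H](c1c(OC(C)=O)cc(OC(C)=O)cc1OC(C)=O)O[Si](C)(C)C | intermediate (not isolated)
5 | (2S)-2-(2,4,6-triacetoxyphenyl)-2,3-dihydro-4H-pyran-4-one | O=C1C[C@@H](c2c(OC(C)=O)cc(OC(C)=O)cc2OC(C)=O)OC=C1 | intermediate
6 | (2S)-5-bromo-2-(2,4,6-triacetoxyphenyl)-2,3-dihydro-4H-pyran-4-one | O=C1C[C@@H](c2c(OC(C)=O)cc(OC(C)=O)cc2OC(C)=O)OC=C1Br | intermediate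
7 | (R)-lavandulol, (2R)-5-methyl-2-(prop-1-en-2-yl)hex-4-en-1-ol | C=C(C)[C@@H](CC=C(C)C)CO | starting material
8 | (R)-lavandulyl iodide, (3R)-3-(iodomethyl)-2,6-dimethylhepta-1,5-diene | C=C(C)[C@@H](CC=C(C)C)CI | intermediate
9 | methyl acetoacetate | COC(=O)CC(C)=O | starting material
10 | methyl (4S)-2-acetyl-7-methyl-4-(prop-1-en-2-yl)oct-6-enoate (both C2 epimers) | C=C(C)[C@@H](CC=C(C)C)CC(C(C)=O)C(=O)OC | intermediate
11 | methyl 2-[(2S)-5-methyl-2-(prop-1-en-2-yl)hex-4-en-1-yl]-3-(trimethylsilyloxy)but-2-enoate (E/Z mixture) | C=C(C)[C@@H](CC=C(C)C)CC(C(=O)OC)=C(C)O[Si](C)(C)C | intermediate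
12 | 1-methoxy-2-[(2S)-5-methyl-2-(prop-1-en-2-yl)hex-4-en-1-yl]-1,3-bis(trimethylsilyloxy)buta-1,3-diene (ketene-acetal geometry unassigned) | C=C(C)[C@@H](CC=C(C)C)CC(C(=C)O[Si](C)(C)C)=C(OC)O[Si](C)(C)C | intermediate
13 | (2S)-4a-bromo-5-methoxy-6-[(2S)-lavandulyl]-2-(2,4,6-triacetoxyphenyl)-5,7-bis(trimethylsilyloxy)-2,3,4a,5,8,8a-hexahydro-4H-chromen-4-one (cis-fused; C4a, C5 and C8a transient and unassigned) | C=C(C)[C@@H](CC=C(C)C)CC1=C(O[Si](C)(C)C)CC2C(Br)(C(=O)C[C@@H](c3c(OC(C)=O)cc(OC(C)=O)cc3OC(C)=O)O2)C1(OC)O[Si](C)(C)C | intermediate (not isolated)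
14 | (2S)-5-hydroxy-6-[(2S)-lavandulyl]-2-(2,4,6-triacetoxyphenyl)-7-(trimethylsilyloxy)chroman-4-one | C=C(C)[C@@H](CC=C(C)C)Cc1c(O[Si](C)(C)C)cc2c(c1O)C(=O)C[C@@H](c1c(OC(C)=O)cc(OC(C)=O)cc1OC(C)=O)O2 | intermediate (not isolated)
15 | (2S)-5,7-dihydroxy-6-[(2S)-5-methyl-2-(prop-1-en-2-yl)hex-4-en-1-yl]-2-(2,4,6-triacetoxyphenyl)chroman-4-one | C=C(C)[C@@H](CC=C(C)C)Cc1c(O)cc2c(c1O)C(=O)C[C@@H](c1c(OC(C)=O)cc(OC(C)=O)cc1OC(C)=O)O2 | intermediate
16 | (2S)-5,7-dihydroxy-6-[(2S)-5-methyl-2-(prop-1-en-2-yl)hex-4-en-1-yl]-2-(2,4,6-trihydroxyphenyl)chroman-4-one | C=C(C)[C@@H](CC=C(C)C)Cc1c(O)cc2c(c1O)C(=O)C[C@@H](c1c(O)cc(O)cc1O)O2 | target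

## Step count and least certain steps

Total: 9 steps. Longest linear sequence: 6 steps (7 → 8 → 10 → 11 → 12 → 15 → 16, steps 4 to 9); the other branch (1 → 2 → 5 → 6, steps 1 to 3) joins at step 8.

**Step 8 (key step, new method).** Three things can go wrong.
- The push–pull double bond of 6 may be too poor a dienophile, so that silyl migration and hydrolysis of the diene outrun cycloaddition.
- Loss of hydrogen bromide may stall, because the C8a hydrogen is not acidic and is cis to bromine in 13; elimination has to wait for loss of the methoxy group. Forcing it with stronger base risks opening ring C at C8a through the C8 enolate and then reductive loss of bromine, which aromatises ring A without O1.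
- The C5 ketal may lose its silyloxy group where methoxy loss is wanted, leaving a 5-methyl ether.

A first remedy inside the step is catalytic Me3SiOTf at low temperature, which favours the stepwise ionic course.

Fallback (sets out from 5 and 12, returns at 15): the two bonds are made one after the other by established reaction types, and divalent palladium supplies the oxidation level in place of bromine. Catalytic Me3SiOTf (CH2Cl2, −78 °C) turns 5 into its 4-silyloxy oxocarbenium ion, and C4′ of 12 adds to it. This is a Mukaiyama–Michael addition, known for bis(silyloxy)dienes with benzopyranones and for silyl enol ethers with dihydropyranones. It gives methyl 2-[(2S)-lavandulyl]-3-(trimethylsilyloxy)-4-[(2S)-2-(2,4,6-triacetoxyphenyl)-4-(trimethylsilyloxy)-3,6-dihydro-2H-pyran-6-yl]but-2-enoate F1. Saegusa–Ito dehydrogenation of the ring silyl enol ether (Pd(OAc)2, MeCN, rt) and aqueous work-up restore the C4a=C8a double bond and give methyl 2-[(2S)-lavandulyl]-3-oxo-4-[(2S)-4-oxo-2-(2,4,6-triacetoxyphenyl)-3,4-dihydro-2H-pyran-6-yl]butanoate F2. Because C8a stays sp2 from here on, O1 can no longer be expelled. DBU (MeCN, 0 °C, short exposure) then deprotonates C8, and the vinylogous enolate closes C4a onto the ester. This is a polyketide-type Claisen condensation, known for pyranone-masked keto esters; it loses the methoxy group and tautomerises to 15. Any acetyl migration onto ring A is harmless because step 9 removes all aryl acetates.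

**Step 2.** Facial discrimination may be poor because the aldehyde is flanked by two ortho acetoxy groups that can crowd or chelate the titanium centre.

Fallback (sets out from 2 and 3, returns at 5): give up catalyst control and resolve. BF3·OEt2 (CH2Cl2, −78 °C; then CF3CO2H) gives racemic 2-(2,4,6-triacetoxyphenyl)-2,3-dihydro-4H-pyran-4-one F3, and preparative chromatography on a polysaccharide chiral stationary phase delivers the S enantiomer, which is 5.

**Step 5.** Substitution at the β-branched carbon is slow, so elimination towards the conjugated diene (the β-hydrogen is allylic) and O-alkylation may take over.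

Fallback (sets out from 7, returns at 10): make the bond by olefination, so that no substitution at the hindered carbon is needed.
- Dess–Martin oxidation of 7 (NaHCO3, CH2Cl2, 0 °C) gives (2R)-5-methyl-2-(prop-1-en-2-yl)hex-4-enal F4.
- F4 is taken at once into a Wittig reaction with Ph3P=CHCO2Me (CH2Cl2, rt) to give methyl (2E,4S)-7-methyl-4-(prop-1-en-2-yl)octa-2,6-dienoate F5.
- Copper hydride conjugate reduction ([CuH(PPh3)]6 cat., PhSiH3, PhMe, rt) touches only the enoate and gives methyl (4R)-7-methyl-4-(prop-1-en-2-yl)oct-6-enoate F6.
- The lithium enolate of F6 (LiN(iPr)2, 2 equiv, THF, −78 °C) is C-acetylated with N-methoxy-N-methylacetamide to give 10.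

**Step 9.** Configuration at C2 may erode by ring opening as the ring-B phenols appear, made worse if the two hindered ortho acetates cleave slowly and exposure must be prolonged.

Fallback (sets out from 1, returns at 16): carry ring B as allyl carbonates, which are electronically equivalent to acetates but are removed without any base or acid.
- Allyl chloroformate and pyridine convert 1 into 2,4,6-tris(allyloxycarbonyloxy)benzaldehyde F7.
- Steps 2 and 3 applied to F7 give (2S)-2-[2,4,6-tris(allyloxycarbonyloxy)phenyl]-2,3-dihydro-4H-pyran-4-one F8 and its 5-bromo derivative (2S)-5-bromo-2-[2,4,6-tris(allyloxycarbonyloxy)phenyl]-2,3-dihydro-4H-pyran-4-one F9.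
- Step 8 with 12 gives (2S)-5,7-dihydroxy-6-[(2S)-lavandulyl]-2-[2,4,6-tris(allyloxycarbonyloxy)phenyl]chroman-4-one F10.
- Tsuji–Trost-type deallylation with the zerovalent palladium catalyst Pd(PPh3)4 and dimedone as acidic allyl acceptor (THF, rt) gives 16.

## Further compounds

F1 | step 8 | methyl 2-[(2S)-lavandulyl]-3-(trimethylsilyloxy)-4-[(2S)-2-(2,4,6-triacetoxyphenyl)-4-(trimethylsilyloxy)-3,6-dihydro-2H-pyran-6-yl]but-2-enoate (C6 of the pyran ring and enol-ether geometry unassigned) | C=C(C)[C@@H](CC=C(C)C)CC(C(=O)OC)=C(CC1C=C(O[Si](C)(C)C)C[C@@H](c2c(OC(C)=O)cc(OC(C)=O)cc2OC(C)=O)O1)O[Si](C)(C)C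
F2 | step 8 | methyl 2-[(2S)-lavandulyl]-3-oxo-4-[(2S)-4-oxo-2-(2,4,6-triacetoxyphenyl)-3,4-dihydro-2H-pyran-6-yl]butanoate (both C2 epimers of the butanoate) | C=C(C)[C@@H](CC=C(C)C)CC(C(=O)OC)C(=O)CC1=CC(=O)C[C@@H](c2c(OC(C)=O)cc(OC(C)=O)cc2OC(C)=O)O1
F3 | step 2 | racemic 2-(2,4,6-triacetoxyphenyl)-2,3-dihydro-4H-pyran-4-one | O=C1CC(c2c(OC(C)=O)cc(OC(C)=O)cc2OC(C)=O)OC=C1
F4 | step 5 | (2R)-5-methyl-2-(prop-1-en-2-yl)hex-4-enal | C=C(C)[C@@H](CC=C(C)C)C=O
F5 | step 5 | methyl (2E,4S)-7-methyl-4-(prop-1-en-2-yl)octa-2,6-dienoate | C=C(C)[C@@H](CC=C(C)C)/C=C/C(=O)OC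
F6 | step 5 | methyl (4R)-7-methyl-4-(prop-1-en-2-yl)oct-6-enoate | C=C(C)[C@@H](CC=C(C)C)CCC(=O)OC
F7 | step 9 | 2,4,6-tris(allyloxycarbonyloxy)benzaldehyde | O=Cc1c(OC(=O)OCC=C)cc(OC(=O)OCC=C)cc1OC(=O)OCC=C
F8 | step 9 | (2S)-2-[2,4,6-tris(allyloxycarbonyloxy)phenyl]-2,3-dihydro-4H-pyran-4-one | O=C1C[C@@H](c2c(OC(=O)OCC=C)cc(OC(=O)OCC=C)cc2OC(=O)OCC=C)OC=C1
F9 | step 9 | (2S)-5-bromo-2-[2,4,6-tris(allyloxycarbonyloxy)phenyl]-2,3-dihydro-4H-pyran-4-one | O=C1C[C@@H](c2c(OC(=O)OCC=C)cc(OC(=O)OCC=C)cc2OC(=O)OCC=C)OC=C1Br
F10 | step 9 | (2S)-5,7-dihydroxy-6-[(2S)-lavandulyl]-2-[2,4,6-tris(allyloxycarbonyloxy)phenyl]chroman-4-one | C=C(C)[C@@H](CC=C(C)C)Cc1c(O)cc2c(c1O)C(=O)C[C@@H](c1c(OC(=O)OCC=C)cc(OC(=O)OCC=C)cc1OC(=O)OCC=C)O2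
A1 | alternative 1 | 2-iodo-3,5-bis(methoxymethoxy)-4-[(2S)-lavandulyl]phenol | C=C(C)[C@@H](CC=C(C)C)Cc1c(OCOC)cc(O)c(I)c1OCOC
A2 | alternative 1 | 2-ethynyl-1,3,5-tris(methoxymethoxy)benzene | C#Cc1c(OCOC)cc(OCOC)cc1OCOC
A3 | alternative 1 | 5,7-bis(methoxymethoxy)-6-[(2S)-lavandulyl]-2-[2,4,6-tris(methoxymethoxy)phenyl]-4H-chromen-4-one | C=C(C)[C@@H](CC=C(C)C)Cc1c(OCOC)cc2oc(-c3c(OCOC)cc(OCOC)cc3OCOC)cc(=O)c2c1OCOC
A4 | alternative 2 | 2,4-bis(tert-butyldimethylsilyloxy)-6-hydroxy-3-[(2S)-lavandulyl]benzaldehyde | C=C(C)[C@@H](CC=C(C)C)Cc1c(O[Si](C)(C)C(C)(C)C)cc(O)c(C=O)c1O[Si](C)(C)C(C)(C)C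
A5 | alternative 2 | 2,4,6-triacetoxystyrene | C=Cc1c(OC(C)=O)cc(OC(C)=O)cc1OC(C)=O
A6 | alternative 2 | (2S)-2,4-cis-4-methoxy-5,7-bis(tert-butyldimethylsilyloxy)-6-[(2S)-lavandulyl]-2-(2,4,6-triacetoxyphenyl)chroman | C=C(C)[C@@H](CC=C(C)C)Cc1c(O[Si](C)(C)C(C)(C)C)cc2c(c1O[Si](C)(C)C(C)(C)C)[C@@H](OC)C[C@@H](c1c(OC(C)=O)cc(OC(C)=O)cc1OC(C)=O)O2
A7 | alternative 3 | (3S)-3-{3,5-bis(tert-butyldimethylsilyloxy)-4-[(2S)-lavandulyl]phenoxy}-3-(2,4,6-triacetoxyphenyl)propanoic acid | C=C(C)[C@@H](CC=C(C)C)Cc1c(O[Si](C)(C)C(C)(C)C)cc(O[C@@H](CC(=O)O)c2c(OC(C)=O)cc(OC(C)=O)cc2OC(C)=O)cc1O[Si](C)(C)C(C)(C)C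
A8 | alternative 3 | (2S)-5,7-bis(tert-butyldimethylsilyloxy)-6-[(2S)-lavandulyl]-2-(2,4,6-triacetoxyphenyl)chroman-4-one | C=C(C)[C@@H](CC=C(C)C)Cc1c(O[Si](C)(C)C(C)(C)C)cc2c(c1O[Si](C)(C)C(C)(C)C)C(=O)C[C@@H](c1c(OC(C)=O)cc(OC(C)=O)cc1OC(C)=O)O2
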